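Remarks on the chemistry (assumptions, one line each)
- Carbon numbers are those of the macrolide: C1 is the lactone carbonyl, the ring runs C1–C41 plus the ring oxygen, and the side chain is C42–C50.
- Structure check: the target is (2E,4Z,20Z,38Z) with 7S,9R,11S,13R,15S,17R,18R,19R,23R,27R,31R,41S,42S,43R,49R; in 72 and 73 every stereocentre, the three anti-acetonides and both alkyne termini map onto 75 atom by atom, so the skeleton needed no correction.
- Design change: the ester of 72 is assembled by olefination at C2=C3 from a phosphonoacetate of the C41 alcohol, so the (2E,4Z)-dienoic acid is never activated.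
- CIP letters are written where they were worked out for that compound; elsewhere each stereocentre has the configuration in the SMILES, which is spatially that of the same carbon in 75.
- salen = N,N′-bis(3,5-di-tert-butylsalicylidene)-1,2-cyclohexanediamine dianion; (S,S)-(salen)Co(OAc) is assumed to hydrolyse the (R)-alkyloxirane and (R,R)-(salen)Co(OAc) the (S)-alkyloxirane.
- (−)-Ipc2B reagents (from (+)-α-pinene) are assumed to add to the Si face of an aldehyde, and (S)-Cl,MeO-BIPHEP is assumed to give the (4S,6S) diol in step 1.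

## Structural features

The target is a single ring, a 42-membered lactone (C1–C41 and the ring oxygen), with a C42–C50 side chain on the lactone carbinol C41. The ring carries a (2E,4Z)-4-methyl-dienoate, an all-anti 1,3-polyol from C7 to C19 (seven oxygens, with the C18 methyl anti to O17 and syn to O19), a Z-alkene at C20–C21, three isolated carbinols at C23, C27 and C31 separated by three methylenes each, and a Z-alkene at C38–C39. C41, C42 and C43 form a contiguous syn,syn triad (O, Me, O), and C49 is an isolated carbinol. The fragile parts are the dienoate (geometric isomerisation, conjugate addition), the allylic C19 carbinol, and the lactone, which sits 1,3 to the free C43 hydroxyl and can migrate. The real difficulty is fifteen stereocentres in four groups that cannot control one another, three Z-configured double bonds, and closure of a very large, flexible ring. The key step exploits the fact that C38=C39 is the only functional group in the C32–C40 methylene stretch: it can be carried as a C38≡C39 triple bond and formed by ring-closing alkyne metathesis, which leaves the C20=C21 alkene and the C2–C5 dienoate alone.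

## Logic of the disconnections

75 ⇒ 74. All nine hydroxyls are released last, cutting six O–Si bonds and three acetal carbons. This keeps every intermediate non-polar and free of OH groups that could acylate or poison the metathesis catalyst. The forward step must remove everything in one acidic fluoride treatment without acyl migration.

74 ⇒ 73. The C38=C39 Z-alkene is traced back to the C38≡C39 alkyne. The gain is geometric certainty; the demand is a semi-hydrogenation that stops at the alkene and leaves three other C=C bonds untouched.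

73 ⇒ 72 (key). The C38≡C39 bond is cut, giving an open diyne with two methyl-capped ends. The ring is opened at its least functionalised point, remote from all stereocentres except C41. The forward step must prefer alkyne over alkene and ring over oligomer.

72 ⇒ 55 + 71. The C2=C3 bond is cut rather than the ester C–O bond. This gives a Z-enal and a phosphonoacetate already carrying the C41 oxygen, so the hindered secondary alcohol is acylated with a simple acid and the sensitive dienoate appears only at the union. The forward olefination must be E-selective and mild enough to leave the Z-enal unisomerised.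

55 ⇒ 48 (through 54, 53, 50, 49). The C4=C5 bond is cut to the C5 aldehyde 50 and phosphonate 51; the oxidation state at C3 is adjusted through 53 and 54, and C5 is unmasked from the ether 48. This postpones the trisubstituted Z-alkene until after the last strongly basic step. The olefination must be Z-selective for a trisubstituted enoate.

48 ⇒ 46 + 31. The C20=C21 bond is cut into a phosphonium salt and an α-silyloxy aldehyde. This splits the chain into the polyol half and the tris-carbinol half at the only point between them that can be made with Z control from simple partners. It demands a salt-free ylide reaction at low temperature so that C19 does not epimerise.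

31 ⇒ 17 + 26 (through 29, 28, 27). The C15–C16 bond is cut (aldol), the C17 carbinol is traced to a ketone, and the C20 aldehyde to a vinyl group. One C–C bond then delivers C15 and, after directed reduction, C17, while 26 brings C18 and C19 ready-made. 26 goes back through 24, 23, 22 and 21 to 18 and 19. The aldol must be 1,3-anti with respect to O13 and the reduction 1,3-anti with respect to O15.

17 ⇒ 8 + 12 (through 16, 15, 14, 13). The same module is applied one unit earlier: the C11–C12 bond is cut (aldol with the enol silane of a four-carbon ketone made from 9) and C13 is traced to a ketone. The stereochemical demands are the same, here relative to O9 and O11.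

8 ⇒ 1 + 2 (through 7, 6, 4, 3). The C6–C7 and C9–C10 bonds are cut together, reducing the C5–C11 unit to a three-carbon diol and two allyl units. C2 symmetry means one catalyst-controlled reaction sets C7 and C9, and the two ends are homotopic, so mono-protection gives a single compound. The demand is clean mono-functionalisation of 6.

46 ⇒ 36 + three units of 33 (through 45–38). The C24–C25, C28–C29 and C32–C33 bonds are cut, each between a primary Grignard carbon and the terminal carbon of the same chiral bromo-epoxide. C23, C27 and C31 all come from one resolved building block and the terminal bromide is reused as the next nucleophile and finally as the phosphonium site. 36 comes from 34 and 35, and 33 from 32. The forward step must open the epoxide without touching the primary bromide.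

71 ⇒ 69 + 70, then 69 ⇒ 68 + 35, 68 ⇒ 65, 65 ⇒ 61 + 62, 61 ⇒ 56 + 57. The ester C–O bond, the C39–C40 bond (acetylide on a terminal epoxide), the epoxide oxygen at C41, the C42–C43 bond (crotylation) and the C47–C48 bond (Grignard on 57) are cut in turn. C49 comes from the chiral pool, C42/C43 from one reagent-controlled step, and C41 from a catalyst-controlled resolution that also leaves O41 free and O43 protected. The demand is a syn-selective crotylation and an epoxide of defined configuration at C41.

## Other disconnections considered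

Alternative 1: The cut is at C8–C9 and C15–C16 at once, in a C2-symmetric C9–C15 diol whose acetonide spans C11/C13. That diol is compound 6 of this route, read as C9–C15 instead of C5–C11. In the forward key step both primary alcohols of 6 would be dehydrogenated in situ by the iridium catalyst and allylated with 2 to give A1, setting C9 and C15 together. In its favour: four stereocentres (C9–C15) would be in place after four steps under catalyst control, with the enantiomeric purity upgraded by the double addition, and no aldehyde is handled. Against it here: A1 has two identical allyl ends that must become the dienoate side and the C17–C19 side, so a statistical mono-functionalisation falls on a more valuable compound. C7 and C17 would still need a further C–C bond each with 1,3-anti control, and C9 and C15 need temporary protection before they can be paired in acetonides with C7 and C17. Comparison: structurally both plans start from the same double allylation (step 1), and mechanistically the reaction is identical. On stereocontrol the alternative is the better, since the chosen plan relies on substrate control in the aldols of steps 8 and 18. On step count for the C9–C15 core the alternative is also the better. The chosen plan differentiates the ends once and early (step 4), each later C–C bond brings two stereocentres, and the C16–C20 unit arrives as one piece. On the need for one desymmetrisation the two are equal.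

Alternative 2: The cut is at C4=C5 inside a temporary six-membered lactone. The methacrylate A3 of the C7 homoallylic alcohol would undergo ring-closing olefin metathesis with a ruthenium alkylidene (second-generation Grubbs catalyst) to give the dihydropyranone A2, with loss of ethylene. The ring forces C3 and C6 cis, so the 4Z geometry is guaranteed; reduction to the lactol and olefination would later give the (2E,4Z)-dienoate. In its favour: the geometry is fixed by the ring rather than by kinetic selectivity (better than step 34), the reagents are simple, and C3 arrives at a useful oxidation level. Against it here: the ruthenium carbene would also engage the methyl-capped alkynes and the C20=C21 alkene, so the metathesis must come before both, and the lactone must then survive the ylide chemistry of the union. O7 serves as the tether, so it cannot sit in a C7/C9 acetonide; the polyol would be protected as in A2 (acetonides on C9/C11 and C13/C15). After ring opening a free C7 hydroxyl faces the dienoate and would need protection. Comparison: the alternative needs about four operations from the C7 alcohol to the dienoate against six here (steps 32–36 and 46), so it is equal or slightly better in step count and better in geometric certainty. The chosen plan is better in compatibility with the alkyne-bearing late intermediates and keeps the six polyol oxygens in three acetonides.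

Alternative 3: The cut is at C20=C21 inside a temporary eight-membered 1,3-dioxa-2-silacyclooctene. The mixed diisopropylsilylene bis-ether A5, linking O19 (vinyl carbinol) and O23 (allyl carbinol), would undergo ring-closing olefin metathesis to A4 with loss of ethylene. In its favour: the medium ring enforces the Z geometry (better than the kinetic Z-selectivity of step 31), and the partners are two terminal alkenes, so there is no epimerisable α-oxygenated aldehyde and no strong base. The silylene also protects O19 and O23 and would fall in the final fluoride step, which is equal to the silyl ethers used here. Against it here: the ruthenium carbene is incompatible with the C38 alkyne, so A4 carries C38 as a silyl ether and the alkyne would have to be built afterwards (about three more steps). The real fragment union is the stepwise formation of two Si–O bonds to two secondary alcohols, one of them hindered at C19, with symmetrical bis-ethers as possible side products. Comparison: mechanistically it is a [2+2]/cycloreversion at ruthenium against an ylide addition and oxaphosphetane collapse here. Counting two silylations and the metathesis against phosphonium formation, oxidative cleavage and Wittig reaction (steps 30, 21, 31), the two are equal. The chosen plan is shorter overall because 46 carries the alkyne from the start; the alternative is better in geometric certainty and in mildness.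

Key step: step 47

## Route

Step 1
Reactants: 1 propane-1,3-diol; 2 prop-2-en-1-yl acetate (allyl acetate)
Product: 3 (4S,6S)-nona-1,8-diene-4,6-diol
Conditions: [Ir(cod)Cl]2 (5 mol %), (S)-Cl,MeO-BIPHEP (10 mol %), 4-chloro-3-nitrobenzoic acid (20 mol %), Cs2CO3 (40 mol %), 2 (10 equiv), 1,4-dioxane, 90 °C
Reagents that add atoms: none
Why: Two-directional iridium-catalysed transfer-hydrogenative allylation (Krische allylation): each CH2OH is dehydrogenated and the aldehyde is allylated by the chiral π-allyliridium, so C7 and C9 are both set by the ligand; the second addition diverts the minor enantiomer into the meso diol, which should leave the C2-symmetric anti diol nearly enantiopure.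

Step 2
Reactants: 3 (4S,6S)-nona-1,8-diene-4,6-diol
Product: 4 (4S,6S)-2,2-dimethyl-4,6-di(prop-2-en-1-yl)-1,3-dioxane
Conditions: 2,2-dimethoxypropane, PPTS (cat.), CH2Cl2, rt
Reagents that add atoms: 2,2-dimethoxypropane, COC(C)(C)OC
Why: Acid-catalysed transacetalisation of a 1,3-diol; the anti diol should give the acetonide without affecting either stereocentre.

Step 3
Reactants: 4 (4S,6S)-2,2-dimethyl-4,6-di(prop-2-en-1-yl)-1,3-dioxane
Product: 6 2,2′-[(4S,6S)-2,2-dimethyl-1,3-dioxane-4,6-diyl]di(ethan-1-ol), via dialdehyde 5 (not isolated)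
Conditions: O3, CH2Cl2–MeOH, −78 °C; then NaBH4, −78 °C → rt
Reagents that add atoms: ozone, [O-][O+]=O
Why: Ozonolysis of both terminal alkenes with reductive borohydride work-up; the stereocentres are not involved and the C2-symmetric diol (C5 and C11 as CH2OH) should result.

Step 4
Reactants: 6 2,2′-[(4S,6S)-2,2-dimethyl-1,3-dioxane-4,6-diyl]di(ethan-1-ol)
Product: 7 2-[(4S,6S)-6-{2-[(4-methoxyphenyl)methoxy]ethyl}-2,2-dimethyl-1,3-dioxan-4-yl]ethan-1-ol
Conditions: Ag2O (1.5 equiv), 4-methoxybenzyl chloride (1.1 equiv), CH2Cl2, rt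
Reagents that add atoms: 4-methoxybenzyl chloride, COc1ccc(CCl)cc1
Why: Silver-oxide-mediated Williamson etherification of a symmetric diol should stop largely at the mono-ether; the two ends are homotopic, so a single mono-ether forms and the chain now has a C5 end (ether) and a C11 end (free OH).

Step 5
Reactants: 7 mono-PMB ether
Product: 8 2-[(4R,6S)-6-{2-[(4-methoxyphenyl)methoxy]ethyl}-2,2-dimethyl-1,3-dioxan-4-yl]acetaldehyde
Conditions: Dess–Martin periodinane, NaHCO3, CH2Cl2, 0 °C → rt
Reagents that add atoms: none
Why: Dess–Martin oxidation of a primary alcohol under buffered, non-epimerising conditions; the β-alkoxy aldehyde (C11) has no α-stereocentre.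

Step 6
Reactants: 9 4-hydroxybutan-2-one
Product: 10 4-{[tert-butyl(dimethyl)silyl]oxy}butan-2-one
Conditions: TBSCl, imidazole, CH2Cl2, 0 °C → rt
Reagents that add atoms: tert-butyl(chloro)dimethylsilane, CC(C)(C)[Si](C)(C)Cl
Why: Standard silylation of a primary alcohol.

Step 7
Reactants: 10 4-{[tert-butyl(dimethyl)silyl]oxy}butan-2-one
Product: 12 tert-butyl(dimethyl){[3-(trimethylsilyloxy)but-3-en-1-yl]oxy}silane, via lithium enolate 11 (not isolated)
Conditions: LiN(iPr)2, THF, −78 °C; then Me3SiCl, −78 °C → 0 °C
Reagents that add atoms: chlorotrimethylsilane, C[Si](C)(C)Cl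
Why: Kinetic deprotonation on the methyl side and O-silylation give the terminal enol silane; the enolate does not lie on the side bearing the β-silyloxy group, so elimination should not compete.

Step 8
Reactants: 8 C5–C11 aldehyde; 12 enol silane (C12–C15)
Product: 13 C5–C15 β-hydroxy ketone (PMB ether at C5; 7,9-anti-acetonide; 11-OH anti to O9; ketone at C13; TBS ether at C15)
Conditions: BF3·OEt2, CH2Cl2, −78 °C
Reagents that add atoms: none
Why: Mukaiyama aldol through an open transition state; the β-oxygen at C9 directs attack to the face that gives the 1,3-anti (9,11-anti) adduct (dipole-minimised conformer, the same sense as under chelation), which sets C11.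

Step 9
Reactants: 13 C5–C15 β-hydroxy ketone
Product: 14 C5–C15 11,13-anti diol (PMB ether at C5; 7,9-anti-acetonide; TBS ether at C15)
Conditions: Me4NBH(OAc)3, MeCN–AcOH (1:1), −30 °C
Reagents that add atoms: none
Why: Evans–Saksena reduction: the C11 hydroxyl exchanges onto boron and delivers hydride intramolecularly through a chair transition state, which sets C13 anti to C11.

Step 10
Reactants: 14 C5–C15 11,13-anti diol
Product: 15 C5–C15 bis-acetonide (PMB ether at C5; anti-acetonides on C7/C9 and C11/C13; TBS ether at C15)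
Conditions: 2,2-dimethoxypropane, PPTS (cat.), CH2Cl2, rt
Reagents that add atoms: 2,2-dimethoxypropane, COC(C)(C)OC
Why: Acetonide formation from the anti-1,3-diol; the primary TBS and PMB ethers are stable to PPTS.

Step 11
Reactants: 15 C5–C15 bis-acetonide
Product: 16 C5–C15 bis-acetonide with free C15 hydroxyl
Conditions: Bu4NF, THF, 0 °C → rt
Reagents that add atoms: none
Why: Fluoride cleavage of the only silyl ether in the molecule.

Step 12
Reactants: 16 C15 alcohol
Product: 17 C5–C15 bis-acetonide C15 aldehyde
Conditions: Dess–Martin periodinane, NaHCO3, CH2Cl2, 0 °C → rt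
Reagents that add atoms: none
Why: Dess–Martin oxidation to the β-alkoxy aldehyde needed for the second aldol module.

Step 13
Reactants: 18 (S)-4-benzyl-3-propanoyl-1,3-oxazolidin-2-one; 19 prop-2-enal (acrolein)
Product: 21 (S)-4-benzyl-3-[(2S,3R)-3-hydroxy-2-methylpent-4-enoyl]-1,3-oxazolidin-2-one, via (Z)-dibutylboron enolate 20 (not isolated)
Conditions: Bu2BOTf, iPr2NEt, CH2Cl2, 0 °C; 19, −78 → 0 °C; then pH 7 buffer, MeOH, H2O2
Reagents that add atoms: none
Why: Evans syn-aldol: the Z-boron enolate reacts through a Zimmerman–Traxler chair in which the benzyl group of the auxiliary blocks one face, giving the (2S,3R) syn adduct (C18 methyl and C19 oxygen).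

Step 14
Reactants: 21 Evans aldol adduct
Product: 22 (2S,3R)-3-hydroxy-N-methoxy-N,2-dimethylpent-4-enamide
Conditions: MeNH(OMe)·HCl, AlMe3, CH2Cl2, −20 °C → rt
Reagents that add atoms: N,O-dimethylhydroxylamine hydrochloride, CNOC.Cl
Why: Weinreb transamination of the imide by the aluminium amide, which is known to work on β-hydroxy imides without retro-aldol; the auxiliary is released for recovery.

Step 15
Reactants: 22 Weinreb amide
Product: 23 (2S,3R)-3-{[tert-butyl(dimethyl)silyl]oxy}-N-methoxy-N,2-dimethylpent-4-enamide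
Conditions: TBSOTf, 2,6-lutidine, CH2Cl2, −78 → 0 °C
Reagents that add atoms: tert-butyldimethylsilyl trifluoromethanesulfonate, CC(C)(C)[Si](C)(C)OS(=O)(=O)C(F)(F)F
Why: Silylation of the secondary allylic alcohol; this TBS group is the final protecting group of O19.

Step 16
Reactants: 23 silylated Weinreb amide
Product: 24 (3S,4R)-4-{[tert-butyl(dimethyl)silyl]oxy}-3-methylhex-5-en-2-one
Conditions: MeMgBr, THF, 0 °C
Reagents that add atoms: methylmagnesium bromide, C[Mg]Br
Why: Grignard addition to a Weinreb amide stops at the chelated tetrahedral intermediate and gives the methyl ketone on work-up; the C18 centre should not epimerise.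

Step 17
Reactants: 24 methyl ketone
Product: 26 tert-butyl{[(3R,4S)-4-methyl-5-(trimethylsilyloxy)hexa-1,5-dien-3-yl]oxy}dimethylsilane, via lithium enolate 25 (not isolated)
Conditions: LiN(iPr)2, THF, −78 °C; then Me3SiCl, −78 °C
Reagents that add atoms: chlorotrimethylsilane, C[Si](C)(C)Cl
Why: Kinetic enolisation at the methyl group (the less hindered α-position) and O-silylation; the C18 stereocentre on the other α-carbon is not deprotonated at −78 °C.

Step 18
Reactants: 17 C5–C15 aldehyde; 26 enol silane (C16–C20)
Product: 27 C5–C20 β-hydroxy ketone (15-OH anti to O13; ketone at C17; C18 methyl; TBS ether at C19; vinyl at C19)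
Conditions: BF3·OEt2, CH2Cl2, −78 °C
Reagents that add atoms: none
Why: Mukaiyama aldol, the same module as step 8: open transition state with 1,3-anti induction from the C13 oxygen sets C15; the stereocentres of the enol silane are remote from the reacting carbon and have little influence.

Step 19
Reactants: 27 C5–C20 β-hydroxy ketone
Product: 28 C5–C20 15,17-anti diol
Conditions: Me4NBH(OAc)3, MeCN–AcOH (1:1), −30 °C
Reagents that add atoms: none
Why: Evans–Saksena reduction with intramolecular hydride delivery from O15 sets C17 anti to C15, which is also anti to the C18 methyl and to O19 as required.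

Step 20
Reactants: 28 15,17-anti diol
Product: 29 C5–C20 tris-acetonide (PMB ether at C5; anti-acetonides on C7/C9 and C11/C13 and C15/C17; TBS ether at C19; terminal vinyl)
Conditions: 2,2-dimethoxypropane, PPTS (cat.), CH2Cl2, rt
Reagents that add atoms: 2,2-dimethoxypropane, COC(C)(C)OC
Why: Acetonide formation from the third anti-diol completes the protecting pattern of the polyol.

Step 21
Reactants: 29 C5–C20 tris-acetonide
Product: 31 C5–C20 tris-acetonide C20 aldehyde (α-silyloxy aldehyde), via vicinal diol 30 (not isolated)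
Conditions: OsO4 (2 mol %), NaIO4, 2,6-lutidine, dioxane–H2O (3:1), rt
Reagents that add atoms: sodium periodate (oxygen, relayed by OsO4), [Na+].[O-]I(=O)(=O)=O
Why: Johnson–Lemieux cleavage of the only alkene: osmylation then periodate scission; chosen over ozone because the PMB ether is inert to it, and the buffered medium should keep C19 from epimerising.

Step 22
Reactants: 32 rac-2-(2-bromoethyl)oxirane
Product: 33 (S)-2-(2-bromoethyl)oxirane
Conditions: (S,S)-(salen)Co(OAc) (0.5 mol %), H2O (0.55 equiv), THF, 0 °C → rt; distillation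
Reagents that add atoms: none
Why: Jacobsen hydrolytic kinetic resolution: the cobalt–salen catalyst hydrolyses the (R)-epoxide by a cooperative bimetallic mechanism and leaves the (S)-epoxide, the source of C23, C27 and C31.

Step 23
Reactants: 34 1-bromo-5-chloropentane; 35 prop-1-yn-1-yllithium
Product: 36 8-chlorooct-2-yne
Conditions: THF–DMPU, −78 °C → rt
Reagents that add atoms: none
Why: SN2 alkylation of the acetylide; bromide is displaced much faster than chloride, so the methyl-capped alkyne (C38) is installed with the chloride kept for the Grignard.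

Step 24
Reactants: 36 8-chlorooct-2-yne; 33 (S)-2-(2-bromoethyl)oxirane
Product: 38 (R)-1-bromododec-10-yn-3-ol, via oct-6-yn-1-ylmagnesium chloride 37 (not isolated)
Conditions: Mg, I2 (cat.), THF, reflux; then CuI (10 mol %), 33, THF, −40 → −20 °C
Reagents that add atoms: none
Why: Copper-catalysed Grignard opening of a terminal epoxide at its CH2 carbon (SN2); at low temperature this should be much faster than coupling at the primary C–Br bond, and C31 keeps the configuration of 33.

Step 25
Reactants: 38 (R)-1-bromododec-10-yn-3-ol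
Product: 39 (R)-[(1-bromododec-10-yn-3-yl)oxy](tert-butyl)dimethylsilane
Conditions: TBSCl, imidazole, DMF, rt
Reagents that add atoms: tert-butyl(chloro)dimethylsilane, CC(C)(C)[Si](C)(C)Cl
Why: Silylation of the secondary alcohol also removes the risk of oxetane formation from the bromo alcohol.

Step 26
Reactants: 39 silylated bromide; 33 (S)-2-(2-bromoethyl)oxirane
Product: 41 (3R,7R)-1-bromo-7-{[tert-butyl(dimethyl)silyl]oxy}hexadec-14-yn-3-ol, via [(3R)-3-silyloxydodec-10-yn-1-yl]magnesium bromide 40 (not isolated)
Conditions: Mg, THF, 40 °C; then CuI (10 mol %), 33, THF, −40 → −20 °C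
Reagents that add atoms: none
Why: Same copper-catalysed epoxide opening; the γ-silyloxy Grignard has no β-leaving group and should be stable, and C27 comes from 33.

Step 27
Reactants: 41 (3R,7R)-bromo alcohol
Product: 42 (3R,7R)-1-bromo-3,7-bis{[tert-butyl(dimethyl)silyl]oxy}hexadec-14-yne
Conditions: TBSCl, imidazole, DMF, rt
Reagents that add atoms: tert-butyl(chloro)dimethylsilane, CC(C)(C)[Si](C)(C)Cl
Why: Silylation of the secondary alcohol.

Step 28
Reactants: 42 bis-silylated bromide; 33 (S)-2-(2-bromoethyl)oxirane
Product: 44 (3R,7S,11R)-1-bromo-7,11-bis{[tert-butyl(dimethyl)silyl]oxy}icos-18-yn-3-ol (C23/C27/C31 as in 75; the 7S letter only reflects CIP ranking), via [(3R,7R)-3,7-bis(silyloxy)hexadec-14-yn-1-yl]magnesium bromide 43 (not isolated)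
Conditions: Mg, THF, 40 °C; then CuI (10 mol %), 33, THF, −40 → −20 °C
Reagents that add atoms: none
Why: Third copper-catalysed epoxide opening sets C23 from 33; the three carbinols come from one enantiopure reagent, so no diastereomer mixture should build up.

Step 29
Reactants: 44 bromo alcohol
Product: 45 (3R,7R,11R)-1-bromo-3,7,11-tris{[tert-butyl(dimethyl)silyl]oxy}icos-18-yne
Conditions: TBSCl, imidazole, DMF, rt
Reagents that add atoms: tert-butyl(chloro)dimethylsilane, CC(C)(C)[Si](C)(C)Cl
Why: Silylation of the secondary alcohol.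

Step 30
Reactants: 45 tris-silylated bromide
Product: 46 [(3R,7R,11R)-3,7,11-tris{[tert-butyl(dimethyl)silyl]oxy}icos-18-yn-1-yl]triphenylphosphonium bromide
Conditions: PPh3 (3 equiv), K2CO3 (cat.), MeCN, 85 °C
Reagents that add atoms: triphenylphosphine, c1ccccc1P(c1ccccc1)c1ccccc1
Why: SN2 quaternisation of triphenylphosphine by an unhindered primary bromide; a trace of base scavenges HBr so the silyl ethers survive.

Step 31
Reactants: 46 phosphonium bromide (C21–C38); 31 C5–C20 aldehyde
Product: 48 C5–C38 chain with the 20Z alkene (PMB ether at C5; three anti-acetonides; TBS ethers at C19/C23/C27/C31; methyl-capped alkyne at C38), via phosphorus ylide 47 (not isolated)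
Conditions: NaN(SiMe3)2, THF, −78 °C; then 31, −78 → −20 °C
Reagents that add atoms: none
Why: Wittig reaction of a salt-free, non-stabilised ylide: kinetic formation of the cis-oxaphosphetane and syn-elimination give the Z-alkene; the low temperature and the fast addition should prevent epimerisation of the α-silyloxy aldehyde.

Step 32
Reactants: 48 C5–C38 PMB ether
Product: 49 C5–C38 primary alcohol (free C5 hydroxyl)
Conditions: DDQ, CH2Cl2–pH 7 buffer, 0 °C
Reagents that add atoms: none
Why: Oxidative cleavage of the PMB ether (hydride abstraction to the oxocarbenium ion, then hydrolysis); silyl ethers, acetonides, the alkyne and the isolated Z-alkene are not electron-rich enough to react, and the buffer protects the acetonides.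

Step 33
Reactants: 49 C5 alcohol
Product: 50 C5–C38 C5 aldehyde
Conditions: Dess–Martin periodinane, NaHCO3, CH2Cl2, 0 °C → rt
Reagents that add atoms: none
Why: Dess–Martin oxidation under buffered conditions.

Step 34
Reactants: 50 C5 aldehyde; 51 ethyl 2-[bis(2,2,2-trifluoroethoxy)phosphoryl]propanoate
Product: 53 ethyl (Z)-2-methyl-enoate of the C3–C38 chain (4Z trisubstituted alkene), via potassium phosphonate carbanion 52 (not isolated)
Conditions: 51, KN(SiMe3)2, 18-crown-6, THF, −78 °C; then 50
Reagents that add atoms: none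
Why: Still–Gennari olefination: the electron-poor phosphonate and the dissociated potassium counter-ion make elimination from the first-formed adduct fast and irreversible, which gives the Z-configured trisubstituted enoate (C4=C5).

Step 35
Reactants: 53 (Z)-enoate
Product: 54 (Z)-allylic alcohol (C3 hydroxyl) of the C3–C38 chain
Conditions: iBu2AlH, CH2Cl2, −78 °C
Reagents that add atoms: none
Why: 1,2-Reduction of the α,β-unsaturated ester by the aluminium hydride; silyl ethers, acetonides and the alkyne are inert at −78 °C.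

Step 36
Reactants: 54 (Z)-allylic alcohol
Product: 55 (Z)-2-methyl-enal of the C3–C38 chain (C3 aldehyde)
Conditions: MnO2, CH2Cl2, rt
Reagents that add atoms: none
Why: Chemoselective allylic oxidation on the MnO2 surface under neutral conditions, which should preserve the Z geometry; the enal is used at once.

Step 37
Reactants: 56 6-bromohex-1-ene; 57 (R)-2-methyloxirane ((R)-propylene oxide)
Product: 59 (R)-non-8-en-2-ol, via hex-5-en-1-ylmagnesium bromide 58 (not isolated)
Conditions: Mg, THF; then CuI (10 mol %), 57, THF, −30 °C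
Reagents that add atoms: none
Why: Copper-catalysed Grignard opening of the epoxide at CH2; C49 comes unchanged from the chiral pool.

Step 38
Reactants: 59 (R)-non-8-en-2-ol
Product: 60 (R)-tert-butyl(dimethyl)(non-8-en-2-yloxy)silane
Conditions: TBSCl, imidazole, DMF, rt
Reagents that add atoms: tert-butyl(chloro)dimethylsilane, CC(C)(C)[Si](C)(C)Cl
Why: Silylation of the secondary alcohol (final protecting group of O49).

Step 39
Reactants: 60 silyl ether
Product: 61 (R)-7-{[tert-butyl(dimethyl)silyl]oxy}octanal
Conditions: O3, CH2Cl2, −78 °C; then PPh3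
Reagents that add atoms: ozone, [O-][O+]=O
Why: Ozonolysis of the terminal alkene with reductive work-up gives the C43 aldehyde.

Step 40
Reactants: 61 (R)-7-silyloxyoctanal; 62 (Z)-but-2-ene
Product: 65 (3R,4R,10R)-10-{[tert-butyl(dimethyl)silyl]oxy}-3-methylundec-1-en-4-ol, via (Z)-but-2-en-1-ylpotassium 63 (not isolated), via (Z)-crotyl-bis(isopinocampheyl)borane 64 (not isolated)
Conditions: 62, KOtBu, n-BuLi, THF, −78 → −45 °C; (−)-Ipc2BOMe, −78 °C; BF3·OEt2; 61, −78 °C; then NaOH, H2O2
Reagents that add atoms: none
Why: Brown crotylation: the (Z)-crotylborane adds through a closed chair transition state, so the Z geometry gives the syn relation of C42 methyl and C43 hydroxyl, and the isopinocampheyl groups from (+)-α-pinene direct attack to the Si face (C43 R, C42 R in this compound).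

Step 41
Reactants: 65 syn homoallylic alcohol
Product: 66 (3R,4R,10R)-4,10-bis{[tert-butyl(dimethyl)silyl]oxy}-3-methylundec-1-ene
Conditions: TBSOTf, 2,6-lutidine, CH2Cl2, −78 → 0 °C
Reagents that add atoms: tert-butyldimethylsilyl trifluoromethanesulfonate, CC(C)(C)[Si](C)(C)OS(=O)(=O)C(F)(F)F
Why: Silylation of the hindered secondary alcohol with the triflate; this fixes O43 as the protected oxygen before O41 is introduced.

Step 42
Reactants: 66 bis-silyl alkene
Product: 67 2-[(2R,3R,9R)-3,9-bis{[tert-butyl(dimethyl)silyl]oxy}decan-2-yl]oxirane (both epimers at the oxirane carbon)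
Conditions: mCPBA, NaHCO3, CH2Cl2, 0 °C → rt
Reagents that add atoms: 3-chloroperoxybenzoic acid, OOC(=O)c1cccc(Cl)c1
Why: Prilezhaev epoxidation of the terminal alkene; little facial bias is expected next to the C42 centre, so the epimer mixture is taken into the resolution.

Step 43
Reactants: 67 epoxide mixture
Product: 68 (R)-2-[(2R,3R,9R)-3,9-bis{[tert-butyl(dimethyl)silyl]oxy}decan-2-yl]oxirane
Conditions: (R,R)-(salen)Co(OAc) (2 mol %), H2O (0.55 equiv), THF–iPrOH, rt
Reagents that add atoms: none
Why: Jacobsen hydrolytic kinetic resolution under catalyst control: the (S)-configured oxirane epimer is hydrolysed to the diol and the (R)-epoxide (C41) remains, separable by chromatography.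

Step 44
Reactants: 68 (R)-epoxide; 35 prop-1-yn-1-yllithium
Product: 69 (5S,6R,7R,13R)-7,13-bis{[tert-butyl(dimethyl)silyl]oxy}-6-methyltetradec-2-yn-5-ol
Conditions: 35 (3 equiv), BF3·OEt2 (3 equiv), THF, −78 °C
Reagents that add atoms: none
Why: BF3-promoted opening of the epoxide by the acetylide at the terminal carbon (Yamaguchi–Hirao alkynylation); C41 is not touched, and the methyl-capped homopropargylic alcohol is formed with O41 free and O43 protected.

Step 45
Reactants: 69 C39–C50 alkynol; 70 2-(diethoxyphosphoryl)acetic acid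
Product: 71 (5S,6R,7R,13R)-7,13-bis{[tert-butyl(dimethyl)silyl]oxy}-6-methyltetradec-2-yn-5-yl 2-(diethoxyphosphoryl)acetate
Conditions: DCC, DMAP (cat.), CH2Cl2, 0 °C → rt
Reagents that add atoms: none
Why: Steglich esterification of the secondary alcohol with a simple, non-isomerisable acid; the ester oxygen of the future lactone is fixed here.

Step 46
Reactants: 55 (Z)-enal (C3–C38); 71 phosphonoacetate (C1–C2 and C39–C50)
Product: 72 ester-linked seco-diyne with the (2E,4Z)-dienoate (three anti-acetonides; six TBS ethers; methyl-capped alkynes at C38 and C39)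
Conditions: Ba(OH)2 (activated), THF–H2O (40:1), 0 °C → rt
Reagents that add atoms: none
Why: Horner–Wadsworth–Emmons olefination with a stabilised phosphonate: reversible addition and syn-elimination give the 2E alkene, and the mild barium base should leave the Z-enal, the ester and the silyl ethers intact; this joins the two halves.

Step 47
Reactants: 72 ester-linked seco-diyne
Product: 73 protected 42-membered cycloalkyne (C38≡C39)
Conditions: Mo(≡CC6H4-4-OMe)(OSiPh3)3 (15 mol %), 5 Å molecular sieves, toluene (1 mM), 80 °C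
Reagents that add atoms: none
Why: Ring-closing alkyne metathesis: the molybdenum alkylidyne adds one methyl-capped alkyne of 72 by [2+2] to a molybdacyclobutadiene, which cycloreverts to a chain-bound alkylidyne; this adds the second alkyne intramolecularly and cycloreversion releases the ring and a small alkylidyne that carries the chain, with but-2-yne as the only by-product. The closest known reaction type is the ring-closing metathesis of methyl-capped diynes by molybdenum alkylidyne silanolate catalysts to large cycloalkynes. One ring is closed, the 42-membered lactone ring, end to end by forming the endocyclic C38≡C39 bond; it is a strain-free macrocyclisation to which small-ring closure rules do not apply. No stereocentre is formed and the fifteen present are untouched under neutral aprotic conditions. Alkyne-over-alkene selectivity comes from the catalyst, since a high-valent Mo≡C unit does not undergo [2+2] with the C20=C21 alkene or the C2–C5 dienoate. Ring-over-oligomer selectivity comes from the 1 mM concentration and the reversibility of the process, which lets oligomers return to the ring. The 5 Å sieves absorb but-2-yne and pull the equilibrium to 73. The substrate has no free hydroxyl, only ethers, esters, acetals and silyl ethers, which this catalyst class tolerates.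

Step 48
Reactants: 73 protected cycloalkyne
Product: 74 protected macrolide with the 38Z alkene
Conditions: H2 (1 atm), Pd on CaCO3 poisoned with Pb(OAc)2, quinoline, EtOAc, rt
Reagents that add atoms: none
Why: Lindlar semi-hydrogenation: syn delivery of hydrogen on the poisoned palladium surface gives the Z-alkene, and the alkyne binds so much more strongly than the alkenes that the C20=C21 alkene and the dienoate should not be reduced if uptake is monitored.

Step 49
Reactants: 74 protected macrolide
Product: 75 CNP0071908.1 (target)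
Conditions: HF (48 % aq.), MeCN, 0 °C → rt
Reagents that add atoms: none
Why: Global deprotection: fluoride under acidic conditions cleaves the six silyl ethers and the aqueous acid hydrolyses the three anti-acetonides (the more labile acetonide type); no base is present, so the lactone and the dienoate should survive.

## Compound list

1 | propane-1,3-diol | OCCCO | starting material
2 | prop-2-en-1-yl acetate | CC(=O)OCC=C | starting material
3 | (4S,6S)-nona-1,8-diene-4,6-diol | C=CC[C@H](O)C[C@@H](O)CC=C | intermediate
4 | (4S,6S)-2,2-dimethyl-4,6-di(prop-2-en-1-yl)-1,3-dioxane | C=CC[C@H](O1)C[C@@H](OC1(C)C)CC=C | intermediate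
5 | 2,2′-[(4R,6R)-2,2-dimethyl-1,3-dioxane-4,6-diyl]diacetaldehyde (not isolated) | O=CC[C@H](O1)C[C@@H](OC1(C)C)CC=O | intermediate
6 | 2,2′-[(4S,6S)-2,2-dimethyl-1,3-dioxane-4,6-diyl]di(ethan-1-ol) | OCC[C@H](O1)C[C@@H](OC1(C)C)CCO | intermediate
7 | 2-[(4S,6S)-6-{2-[(4-methoxyphenyl)methoxy]ethyl}-2,2-dimethyl-1,3-dioxan-4-yl]ethan-1-ol | COc1ccc(COCC[C@H](O2)C[C@@H](OC2(C)C)CCO)cc1 | intermediate
8 | 2-[(4R,6S)-6-{2-[(4-methoxyphenyl)methoxy]ethyl}-2,2-dimethyl-1,3-dioxan-4-yl]acetaldehyde | COc1ccc(COCC[C@H](O2)C[C@@H](OC2(C)C)CC=O)cc1 | intermediate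
9 | 4-hydroxybutan-2-one | CC(=O)CCO | starting material
10 | 4-{[tert-butyl(dimethyl)silyl]oxy}butan-2-one | CC(=O)CCO[Si](C)(C)C(C)(C)C | intermediate
11 | lithium 4-{[tert-butyl(dimethyl)silyl]oxy}but-1-en-2-olate (not isolated) | [Li]OC(=C)CCO[Si](C)(C)C(C)(C)C | intermediate
12 | tert-butyl(dimethyl){[3-(trimethylsilyloxy)but-3-en-1-yl]oxy}silane | C=C(O[Si](C)(C)C)CCO[Si](C)(C)C(C)(C)C | intermediate
13 | C5–C15 β-hydroxy ketone (5-OPMB, 7,9-acetonide, 11-OH, 13-ketone, 15-OTBS) | COc1ccc(COCC[C@H](O2)C[C@@H](OC2(C)C)C[C@H](O)CC(=O)CCO[Si](C)(C)C(C)(C)C)cc1 | intermediate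
14 | C5–C15 11,13-anti diol (5-OPMB, 7,9-acetonide, 15-OTBS) | COc1ccc(COCC[C@H](O2)C[C@@H](OC2(C)C)C[C@H](O)C[C@@H](O)CCO[Si](C)(C)C(C)(C)C)cc1 | intermediate
15 | C5–C15 bis-acetonide (5-OPMB, 15-OTBS) | COc1ccc(COCC[C@H](O2)C[C@@H](OC2(C)C)C[C@H](O2)C[C@@H](OC2(C)C)CCO[Si](C)(C)C(C)(C)C)cc1 | intermediate
16 | C5–C15 bis-acetonide, C15 alcohol | COc1ccc(COCC[C@H](O2)C[C@@H](OC2(C)C)C[C@H](O2)C[C@@H](OC2(C)C)CCO)cc1 | intermediate
17 | C5–C15 bis-acetonide, C15 aldehyde | COc1ccc(COCC[C@H](O2)C[C@@H](OC2(C)C)C[C@H](O2)C[C@@H](OC2(C)C)CC=O)cc1 | intermediate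
18 | (S)-4-benzyl-3-propanoyl-1,3-oxazolidin-2-one | CCC(=O)N1[C@@H](Cc2ccccc2)COC1=O | starting material
19 | prop-2-enal | C=CC=O | starting material
20 | (Z)-dibutylboron enolate of 18 (not isolated) | C/C=C(\OB(CCCC)CCCC)N1[C@@H](Cc2ccccc2)COC1=O | intermediate
21 | (S)-4-benzyl-3-[(2S,3R)-3-hydroxy-2-methylpent-4-enoyl]-1,3-oxazolidin-2-one | O=C1OC[C@H](Cc2ccccc2)N1C(=O)[C@@H](C)[C@H](O)C=C | intermediate
22 | (2S,3R)-3-hydroxy-N-methoxy-N,2-dimethylpent-4-enamide | CON(C)C(=O)[C@@H](C)[C@H](O)C=C | intermediate
23 | (2S,3R)-3-{[tert-butyl(dimethyl)silyl]oxy}-N-methoxy-N,2-dimethylpent-4-enamide | CON(C)C(=O)[C@@H](C)[C@H](O[Si](C)(C)C(C)(C)C)C=C | intermediate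
24 | (3S,4R)-4-{[tert-butyl(dimethyl)silyl]oxy}-3-methylhex-5-en-2-one | CC(=O)[C@@H](C)[C@H](O[Si](C)(C)C(C)(C)C)C=C | intermediate
25 | lithium enolate of 24 (methyl side; not isolated) | [Li]OC(=C)[C@@H](C)[C@H](O[Si](C)(C)C(C)(C)C)C=C | intermediate
26 | tert-butyl{[(3R,4S)-4-methyl-5-(trimethylsilyloxy)hexa-1,5-dien-3-yl]oxy}dimethylsilane | C=C(O[Si](C)(C)C)[C@@H](C)[C@H](O[Si](C)(C)C(C)(C)C)C=C | intermediate
27 | C5–C20 β-hydroxy ketone (15-OH, 17-ketone, 19-OTBS, vinyl) | COc1ccc(COCC[C@H](O2)C[C@@H](OC2(C)C)C[C@H](O2)C[C@@H](OC2(C)C)C[C@H](O)CC(=O)[C@@H](C)[C@H](O[Si](C)(C)C(C)(C)C)C=C)cc1 | intermediate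
28 | C5–C20 15,17-anti diol | COc1ccc(COCC[C@H](O2)C[C@@H](OC2(C)C)C[C@H](O2)C[C@@H](OC2(C)C)C[C@H](O)C[C@@H](O)[C@@H](C)[C@H](O[Si](C)(C)C(C)(C)C)C=C)cc1 | intermediate
29 | C5–C20 tris-acetonide with terminal vinyl | COc1ccc(COCC[C@H](O2)C[C@@H](OC2(C)C)C[C@H](O2)C[C@@H](OC2(C)C)C[C@H](O2)C[C@@H](OC2(C)C)[C@@H](C)[C@H](O[Si](C)(C)C(C)(C)C)C=C)cc1 | intermediate
30 | vicinal diol from 29 (both epimers at C20; not isolated) | COc1ccc(COCC[C@H](O2)C[C@@H](OC2(C)C)C[C@H](O2)C[C@@H](OC2(C)C)C[C@H](O2)C[C@@H](OC2(C)C)[C@@H](C)[C@H](O[Si](C)(C)C(C)(C)C)C(O)CO)cc1 | intermediate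
31 | C5–C20 tris-acetonide, C20 aldehyde | COc1ccc(COCC[C@H](O2)C[C@@H](OC2(C)C)C[C@H](O2)C[C@@H](OC2(C)C)C[C@H](O2)C[C@@H](OC2(C)C)[C@@H](C)[C@H](O[Si](C)(C)C(C)(C)C)C=O)cc1 | intermediate
32 | rac-2-(2-bromoethyl)oxirane | BrCCC1CO1 | starting material
33 | (S)-2-(2-bromoethyl)oxirane | BrCC[C@H]1CO1 | intermediate
34 | 1-bromo-5-chloropentane | ClCCCCCBr | starting material
35 | prop-1-yn-1-yllithium | [Li]C#CC | starting material
36 | 8-chlorooct-2-yne | CC#CCCCCCCl | intermediate
37 | oct-6-yn-1-ylmagnesium chloride (not isolated) | CC#CCCCCC[Mg]Cl | intermediate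
38 | (R)-1-bromododec-10-yn-3-ol | BrCC[C@H](O)CCCCCCC#CC | intermediate
39 | (R)-[(1-bromododec-10-yn-3-yl)oxy](tert-butyl)dimethylsilane | BrCC[C@H](O[Si](C)(C)C(C)(C)C)CCCCCCC#CC | intermediate
40 | [(3R)-3-{[tert-butyl(dimethyl)silyl]oxy}dodec-10-yn-1-yl]magnesium bromide (not isolated) | Br[Mg]CC[C@H](O[Si](C)(C)C(C)(C)C)CCCCCCC#CC | intermediate
41 | (3R,7R)-1-bromo-7-{[tert-butyl(dimethyl)silyl]oxy}hexadec-14-yn-3-ol | BrCC[C@H](O)CCC[C@H](O[Si](C)(C)C(C)(C)C)CCCCCCC#CC | intermediate
42 | (3R,7R)-1-bromo-3,7-bis{[tert-butyl(dimethyl)silyl]oxy}hexadec-14-yne | BrCC[C@H](O[Si](C)(C)C(C)(C)C)CCC[C@H](O[Si](C)(C)C(C)(C)C)CCCCCCC#CC | intermediate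
43 | Grignard reagent of 42 (not isolated) | Br[Mg]CC[C@H](O[Si](C)(C)C(C)(C)C)CCC[C@H](O[Si](C)(C)C(C)(C)C)CCCCCCC#CC | intermediate
44 | (3R,7S,11R)-1-bromo-7,11-bis{[tert-butyl(dimethyl)silyl]oxy}icos-18-yn-3-ol | BrCC[C@H](O)CCC[C@H](O[Si](C)(C)C(C)(C)C)CCC[C@H](O[Si](C)(C)C(C)(C)C)CCCCCCC#CC | intermediate
45 | (3R,7R,11R)-1-bromo-3,7,11-tris{[tert-butyl(dimethyl)silyl]oxy}icos-18-yne | BrCC[C@H](O[Si](C)(C)C(C)(C)C)CCC[C@H](O[Si](C)(C)C(C)(C)C)CCC[C@H](O[Si](C)(C)C(C)(C)C)CCCCCCC#CC | intermediate
46 | [(3R,7R,11R)-3,7,11-tris{[tert-butyl(dimethyl)silyl]oxy}icos-18-yn-1-yl]triphenylphosphonium bromide | [Br-].c1ccccc1[P+](c1ccccc1)(c1ccccc1)CC[C@H](O[Si](C)(C)C(C)(C)C)CCC[C@H](O[Si](C)(C)C(C)(C)C)CCC[C@H](O[Si](C)(C)C(C)(C)C)CCCCCCC#CC | intermediate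
47 | ylide of 46 (not isolated) | c1ccccc1P(c1ccccc1)(c1ccccc1)=CC[C@H](O[Si](C)(C)C(C)(C)C)CCC[C@H](O[Si](C)(C)C(C)(C)C)CCC[C@H](O[Si](C)(C)C(C)(C)C)CCCCCCC#CC | intermediate
48 | C5–C38 chain, 20Z, 5-OPMB | COc1ccc(COCC[C@H](O2)C[C@@H](OC2(C)C)C[C@H](O2)C[C@@H](OC2(C)C)C[C@H](O2)C[C@@H](OC2(C)C)[C@@H](C)[C@H](O[Si](C)(C)C(C)(C)C)/C=C\C[C@H](O[Si](C)(C)C(C)(C)C)CCC[C@H](O[Si](C)(C)C(C)(C)C)CCC[C@H](O[Si](C)(C)C(C)(C)C)CCCCCCC#CC)cc1 | intermediate
49 | C5–C38 chain, C5 alcohol | OCC[C@H](O2)C[C@@H](OC2(C)C)C[C@H](O2)C[C@@H](OC2(C)C)C[C@H](O2)C[C@@H](OC2(C)C)[C@@H](C)[C@H](O[Si](C)(C)C(C)(C)C)/C=C\C[C@H](O[Si](C)(C)C(C)(C)C)CCC[C@H](O[Si](C)(C)C(C)(C)C)CCC[C@H](O[Si](C)(C)C(C)(C)C)CCCCCCC#CC | intermediate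
50 | C5–C38 chain, C5 aldehyde | O=CC[C@H](O2)C[C@@H](OC2(C)C)C[C@H](O2)C[C@@H](OC2(C)C)C[C@H](O2)C[C@@H](OC2(C)C)[C@@H](C)[C@H](O[Si](C)(C)C(C)(C)C)/C=C\C[C@H](O[Si](C)(C)C(C)(C)C)CCC[C@H](O[Si](C)(C)C(C)(C)C)CCC[C@H](O[Si](C)(C)C(C)(C)C)CCCCCCC#CC | intermediate
51 | ethyl 2-[bis(2,2,2-trifluoroethoxy)phosphoryl]propanoate | CCOC(=O)C(C)P(=O)(OCC(F)(F)F)OCC(F)(F)F | starting material
52 | potassium salt of the carbanion of 51 (not isolated) | CCOC(=O)[C-](C)P(=O)(OCC(F)(F)F)OCC(F)(F)F.[K+] | intermediate
53 | C3–C38 ethyl (Z)-2-methyl-enoate | CCOC(=O)/C(C)=C\C[C@H](O2)C[C@@H](OC2(C)C)C[C@H](O2)C[C@@H](OC2(C)C)C[C@H](O2)C[C@@H](OC2(C)C)[C@@H](C)[C@H](O[Si](C)(C)C(C)(C)C)/C=C\C[C@H](O[Si](C)(C)C(C)(C)C)CCC[C@H](O[Si](C)(C)C(C)(C)C)CCC[C@H](O[Si](C)(C)C(C)(C)C)CCCCCCC#CC | intermediate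
54 | C3–C38 (Z)-allylic alcohol | OC/C(C)=C\C[C@H](O2)C[C@@H](OC2(C)C)C[C@H](O2)C[C@@H](OC2(C)C)C[C@H](O2)C[C@@H](OC2(C)C)[C@@H](C)[C@H](O[Si](C)(C)C(C)(C)C)/C=C\C[C@H](O[Si](C)(C)C(C)(C)C)CCC[C@H](O[Si](C)(C)C(C)(C)C)CCC[C@H](O[Si](C)(C)C(C)(C)C)CCCCCCC#CC | intermediate
55 | C3–C38 (Z)-2-methyl-enal | O=C/C(C)=C\C[C@H](O2)C[C@@H](OC2(C)C)C[C@H](O2)C[C@@H](OC2(C)C)C[C@H](O2)C[C@@H](OC2(C)C)[C@@H](C)[C@H](O[Si](C)(C)C(C)(C)C)/C=C\C[C@H](O[Si](C)(C)C(C)(C)C)CCC[C@H](O[Si](C)(C)C(C)(C)C)CCC[C@H](O[Si](C)(C)C(C)(C)C)CCCCCCC#CC | intermediate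
56 | 6-bromohex-1-ene | C=CCCCCBr | starting material
57 | (R)-2-methyloxirane | C[C@@H]1CO1 | starting material
58 | hex-5-en-1-ylmagnesium bromide (not isolated) | C=CCCCC[Mg]Br | intermediate
59 | (R)-non-8-en-2-ol | C=CCCCCC[C@@H](C)O | intermediate
60 | (R)-tert-butyl(dimethyl)(non-8-en-2-yloxy)silane | C=CCCCCC[C@@H](C)O[Si](C)(C)C(C)(C)C | intermediate
61 | (R)-7-{[tert-butyl(dimethyl)silyl]oxy}octanal | O=CCCCCC[C@@H](C)O[Si](C)(C)C(C)(C)C | intermediate
62 | (Z)-but-2-ene | C/C=C\C | starting material
63 | (Z)-but-2-en-1-ylpotassium (not isolated) | C/C=C\C[K] | intermediate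
64 | (Z)-but-2-en-1-yl-bis(isopinocampheyl)borane, Ipc from (+)-α-pinene (not isolated) | C/C=C\CB([C@@H]1C[C@@H]2C[C@H]([C@H]1C)C2(C)C)[C@@H]1C[C@@H]2C[C@H]([C@H]1C)C2(C)C | intermediate
65 | (3R,4R,10R)-10-{[tert-butyl(dimethyl)silyl]oxy}-3-methylundec-1-en-4-ol | C=C[C@@H](C)[C@H](O)CCCCC[C@@H](C)O[Si](C)(C)C(C)(C)C | intermediate
66 | (3R,4R,10R)-4,10-bis{[tert-butyl(dimethyl)silyl]oxy}-3-methylundec-1-ene | C=C[C@@H](C)[C@H](O[Si](C)(C)C(C)(C)C)CCCCC[C@@H](C)O[Si](C)(C)C(C)(C)C | intermediate
67 | 2-[(2R,3R,9R)-3,9-bis{[tert-butyl(dimethyl)silyl]oxy}decan-2-yl]oxirane (epimers at the oxirane carbon) | C1OC1[C@@H](C)[C@H](O[Si](C)(C)C(C)(C)C)CCCCC[C@@H](C)O[Si](C)(C)C(C)(C)C | intermediate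
68 | (R)-2-[(2R,3R,9R)-3,9-bis{[tert-butyl(dimethyl)silyl]oxy}decan-2-yl]oxirane | O1C[C@H]1[C@@H](C)[C@H](O[Si](C)(C)C(C)(C)C)CCCCC[C@@H](C)O[Si](C)(C)C(C)(C)C | intermediate
69 | (5S,6R,7R,13R)-7,13-bis{[tert-butyl(dimethyl)silyl]oxy}-6-methyltetradec-2-yn-5-ol | CC#CC[C@H](O)[C@@H](C)[C@H](O[Si](C)(C)C(C)(C)C)CCCCC[C@@H](C)O[Si](C)(C)C(C)(C)C | intermediate
70 | 2-(diethoxyphosphoryl)acetic acid | CCOP(=O)(OCC)CC(=O)O | starting material
71 | (5S,6R,7R,13R)-7,13-bis{[tert-butyl(dimethyl)silyl]oxy}-6-methyltetradec-2-yn-5-yl 2-(diethoxyphosphoryl)acetate | CCOP(=O)(OCC)CC(=O)O[C@@H](CC#CC)[C@@H](C)[C@H](O[Si](C)(C)C(C)(C)C)CCCCC[C@@H](C)O[Si](C)(C)C(C)(C)C | intermediate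
72 | ester-linked seco-diyne (three acetonides, six TBS ethers) | CC#CC[C@@H]([C@@H](C)[C@H](O[Si](C)(C)C(C)(C)C)CCCCC[C@@H](C)O[Si](C)(C)C(C)(C)C)OC(=O)\C=C\C(C)=C/C[C@H](O2)C[C@@H](OC2(C)C)C[C@H](O2)C[C@@H](OC2(C)C)C[C@H](O2)C[C@@H](OC2(C)C)[C@@H](C)[C@H](O[Si](C)(C)C(C)(C)C)/C=C\C[C@H](O[Si](C)(C)C(C)(C)C)CCC[C@H](O[Si](C)(C)C(C)(C)C)CCC[C@H](O[Si](C)(C)C(C)(C)C)CCCCCCC#CC | intermediate
73 | protected 42-membered cycloalkyne | CC1=C/C[C@H](O2)C[C@@H](OC2(C)C)C[C@H](O2)C[C@@H](OC2(C)C)C[C@H](O2)C[C@@H](OC2(C)C)[C@@H](C)[C@H](O[Si](C)(C)C(C)(C)C)/C=C\C[C@H](O[Si](C)(C)C(C)(C)C)CCC[C@H](O[Si](C)(C)C(C)(C)C)CCC[C@H](O[Si](C)(C)C(C)(C)C)CCCCCCC#CC[C@@H]([C@@H](C)[C@H](O[Si](C)(C)C(C)(C)C)CCCCC[C@@H](C)O[Si](C)(C)C(C)(C)C)OC(=O)\C=C\1 | intermediate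
74 | protected macrolide, 38Z | CC1=C/C[C@H](O2)C[C@@H](OC2(C)C)C[C@H](O2)C[C@@H](OC2(C)C)C[C@H](O2)C[C@@H](OC2(C)C)[C@@H](C)[C@H](O[Si](C)(C)C(C)(C)C)/C=C\C[C@H](O[Si](C)(C)C(C)(C)C)CCC[C@H](O[Si](C)(C)C(C)(C)C)CCC[C@H](O[Si](C)(C)C(C)(C)C)CCCCCC/C=C\C[C@@H]([C@@H](C)[C@H](O[Si](C)(C)C(C)(C)C)CCCCC[C@@H](C)O[Si](C)(C)C(C)(C)C)OC(=O)\C=C\1 | intermediate
75 | CNP0071908.1 | CC1=C/C[C@H](O)C[C@@H](O)C[C@H](O)C[C@@H](O)C[C@H](O)C[C@@H](O)[C@@H](C)[C@H](O)/C=C\C[C@H](O)CCC[C@H](O)CCC[C@H](O)CCCCCC/C=C\C[C@@H]([C@@H](C)[C@H](O)CCCCC[C@@H](C)O)OC(=O)\C=C\1 | target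

## Step count and uncertain steps

Total: 49 steps. Longest linear sequence: 24 steps (1–5, 8–12, 18–21, 31–36, 46–49), from 1 to 75.

Step 47 (key step). The most likely failure is intermolecular metathesis outrunning ring closure, because the two alkyne ends of a 42-membered ring meet rarely, together with slow catalyst turnover near the branched C41 centre or catalyst death from traces of moisture. Fallback: set out from 55 and 71 and join them first by alkyne cross-metathesis with the same molybdenum alkylidyne and sieves, using 71 in excess, to give the open enal phosphonoacetate F1, in which C38≡C39 already exists. F1 is then closed at C2=C3 by an intramolecular Horner–Wadsworth–Emmons reaction at high dilution (Ba(OH)2, or LiCl with iPr2NEt), a ring closure known for very large dienoate lactones. This returns to the route at 73.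

Step 8. The likely failure is poor facial selectivity in the aldol, because the directing β-oxygen at C9 is locked in the acetonide ring and its 1,3-anti bias may be modest; some loss of the acetonide to the Lewis acid is also possible. Fallback: set out from 8 and build C11 and C13 under reagent control. Allylation with (+)-Ipc2B(allyl) gives the homoallylic alcohol F2, which is silylated (Et3SiCl, imidazole) to the triethylsilyl ether F3 and cleaved (OsO4, NaIO4) to the aldehyde F4. A second allylation with (−)-Ipc2B(allyl) gives the anti alcohol F5; acid-catalysed exchange of the silyl ether for the acetonide (PPTS, 2,2-dimethoxypropane) gives the bis-acetonide alkene F6, and oxidative cleavage of its alkene returns to the route at 17.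

Step 18. The likely failure is again insufficient 1,3-anti induction, here with two valuable partners, and transfer of the silyl group giving mixtures of silylated and free aldol. Fallback: set out from ketone 24 and aldehyde 17 and run a boron aldol ((c-C6H11)2BCl, Et3N, then 17; oxidative work-up). The closed chair transition state moves control from the aldehyde to the ketone (1,4-syn induction by the C18 methyl, which is the sense needed, and which isopinocampheyl ligands on boron could reinforce). This makes no new compound and returns to the route at 27.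

Step 24 (and likewise steps 26 and 28). The likely failure is competing copper-catalysed coupling at the primary C–Br bond of 33 or of the product, or cyclisation of the bromo-alkoxide to an oxetane during warming. Fallback: set out from 36 and open, under the same copper catalysis, the silyl ether epoxide (S)-tert-butyl(dimethyl)[2-(oxiran-2-yl)ethoxy]silane F7, which has no halide. The resulting alcohol F8 is silylated to the bis-silyl ether F9, the primary silyl ether is removed selectively (HF·pyridine, pyridine, THF) to give the primary alcohol F10, and an Appel bromination (CBr4, PPh3) returns to the route at 39.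

Step 43. The likely failure is slow and incompletely selective hydrolysis, since the oxirane is α-branched and flanked by a bulky silyl ether; at best half of the material is lost. Fallback: set out from 65 and let the free C43 hydroxyl direct the oxygenation. Boc2O with DMAP gives the tert-butyl carbonate F11; iodocarbonate cyclisation (IBr, toluene, −85 °C) gives the cyclic iodocarbonate F12 with O41 syn to O43; K2CO3 in MeOH gives the epoxy alcohol F13; silylation (TBSOTf, 2,6-lutidine) returns to the route at 68.

Step 49. The likely failure is migration of the acyl group from O41 to the neighbouring O43 once both are free, incomplete removal of the hindered C43 silyl ether, or ionisation at the allylic C19 position under prolonged acid. Fallback: set out from 74 and separate the two deprotections. Buffered HF·pyridine in THF removes the silyl ethers to give the hexaol tris-acetonide F14, and brief treatment with aqueous acetic acid then hydrolyses the acetonides and returns to the route at 75.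

## Further compounds

F1 | step 47 | open C3 enal / C41 phosphonoacetate joined at C38≡C39 | O=C/C(C)=C\C[C@H](O2)C[C@@H](OC2(C)C)C[C@H](O2)C[C@@H](OC2(C)C)C[C@H](O2)C[C@@H](OC2(C)C)[C@@H](C)[C@H](O[Si](C)(C)C(C)(C)C)/C=C\C[C@H](O[Si](C)(C)C(C)(C)C)CCC[C@H](O[Si](C)(C)C(C)(C)C)CCC[C@H](O[Si](C)(C)C(C)(C)C)CCCCCCC#CC[C@H](OC(=O)CP(=O)(OCC)OCC)[C@@H](C)[C@H](O[Si](C)(C)C(C)(C)C)CCCCC[C@@H](C)O[Si](C)(C)C(C)(C)C
F2 | step 8 | C5–C14 homoallylic alcohol (11-OH anti to O9) | COc1ccc(COCC[C@H](O2)C[C@@H](OC2(C)C)C[C@H](O)CC=C)cc1
F3 | step 8 | triethylsilyl ether of F2 | COc1ccc(COCC[C@H](O2)C[C@@H](OC2(C)C)C[C@H](O[Si](CC)(CC)CC)CC=C)cc1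
F4 | step 8 | C5–C13 aldehyde (11-OTES) | COc1ccc(COCC[C@H](O2)C[C@@H](OC2(C)C)C[C@H](O[Si](CC)(CC)CC)CC=O)cc1
F5 | step 8 | C5–C16 homoallylic alcohol (11-OTES, 13-OH anti) | COc1ccc(COCC[C@H](O2)C[C@@H](OC2(C)C)C[C@H](O[Si](CC)(CC)CC)C[C@@H](O)CC=C)cc1
F6 | step 8 | C5–C16 bis-acetonide terminal alkene | COc1ccc(COCC[C@H](O2)C[C@@H](OC2(C)C)C[C@H](O2)C[C@@H](OC2(C)C)CC=C)cc1
F0 | step 18 | none | none
F7 | step 24 | (S)-tert-butyl(dimethyl)[2-(oxiran-2-yl)ethoxy]silane | CC(C)(C)[Si](C)(C)OCC[C@H]1CO1
F8 | step 24 | (R)-1-{[tert-butyl(dimethyl)silyl]oxy}dodec-10-yn-3-ol | CC(C)(C)[Si](C)(C)OCC[C@H](O)CCCCCCC#CC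
F9 | step 24 | (R)-1,3-bis{[tert-butyl(dimethyl)silyl]oxy}dodec-10-yne | CC(C)(C)[Si](C)(C)OCC[C@H](O[Si](C)(C)C(C)(C)C)CCCCCCC#CC
F10 | step 24 | (R)-3-{[tert-butyl(dimethyl)silyl]oxy}dodec-10-yn-1-ol | OCC[C@H](O[Si](C)(C)C(C)(C)C)CCCCCCC#CC
F11 | step 43 | tert-butyl carbonate of 65 | C=C[C@@H](C)[C@H](OC(=O)OC(C)(C)C)CCCCC[C@@H](C)O[Si](C)(C)C(C)(C)C
F12 | step 43 | cyclic iodocarbonate (4-iodomethyl-5-methyl-6-alkyl-1,3-dioxan-2-one, all-cis) | IC[C@@H]1OC(=O)O[C@H](CCCCC[C@@H](C)O[Si](C)(C)C(C)(C)C)[C@@H]1C
F13 | step 43 | epoxy alcohol (C40–C41 epoxide, free 43-OH) | O1C[C@H]1[C@@H](C)[C@H](O)CCCCC[C@@H](C)O[Si](C)(C)C(C)(C)C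
F14 | step 49 | macrolide hexaol tris-acetonide | CC1=C/C[C@H](O2)C[C@@H](OC2(C)C)C[C@H](O2)C[C@@H](OC2(C)C)C[C@H](O2)C[C@@H](OC2(C)C)[C@@H](C)[C@H](O)/C=C\C[C@H](O)CCC[C@H](O)CCC[C@H](O)CCCCCC/C=C\C[C@@H]([C@@H](C)[C@H](O)CCCCC[C@@H](C)O)OC(=O)\C=C\1
A1 | alternative 1 | C2-symmetric bis-homoallylic diol (C6–C18, acetonide on C11/C13) | C=CC[C@@H](O)C[C@H](O2)C[C@@H](OC2(C)C)C[C@H](O)CC=C
A2 | alternative 2 | C3–C19 α-methyl unsaturated δ-lactone | CC1=CC[C@H](OC1=O)C[C@@H](O2)C[C@H](OC2(C)C)C[C@@H](O2)C[C@H](OC2(C)C)C[C@@H](O[Si](C)(C)C(C)(C)C)[C@@H](C)COCc1ccc(OC)cc1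
A3 | alternative 2 | methacrylate of the C7 homoallylic alcohol | C=C(C)C(=O)O[C@@H](CC=C)C[C@@H](O2)C[C@H](OC2(C)C)C[C@@H](O2)C[C@H](OC2(C)C)C[C@@H](O[Si](C)(C)C(C)(C)C)[C@@H](C)COCc1ccc(OC)cc1
A4 | alternative 3 | C5–C38 chain with the 20Z alkene in the cyclic silylene | COc1ccc(cc1)COCC[C@H](O2)C[C@@H](OC2(C)C)C[C@H](O2)C[C@@H](OC2(C)C)C[C@H](O2)C[C@@H](OC2(C)C)[C@@H](C)[C@H]3/C=C\C[C@H](O[Si](C(C)C)(C(C)C)O3)CCC[C@H](O[Si](C)(C)C(C)(C)C)CCC[C@H](O[Si](C)(C)C(C)(C)C)CCCCCCCO[Si](c1ccccc1)(c1ccccc1)C(C)(C)C
A5 | alternative 3 | mixed diisopropylsilylene bis-ether (C19 vinyl carbinol and C23 allyl carbinol) | COc1ccc(cc1)COCC[C@H](O2)C[C@@H](OC2(C)C)C[C@H](O2)C[C@@H](OC2(C)C)C[C@H](O2)C[C@@H](OC2(C)C)[C@@H](C)[C@@H](C=C)O[Si](C(C)C)(C(C)C)O[C@@H](CC=C)CCC[C@H](O[Si](C)(C)C(C)(C)C)CCC[C@H](O[Si](C)(C)C(C)(C)C)CCCCCCCO[Si](c1ccccc1)(c1ccccc1)C(C)(C)C
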